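**Retrosynthetic overview**
- Last operation: removal of two O‑benzyl groups from the bis‑benzyl ether of the target.
- Key disconnection: the lactone C–O bond and the C4a–C5 bond of the resorcinol ring are cut together. This unravels the bicyclic core to an open‑chain 3‑aryl‑5,7,9‑trioxoundec‑10‑enoic acid (a polyketide‑like chain). In the forward direction the resorcinol ring is built first by aldol aromatisation and the lactone closes directly afterwards in the same pot.
- The triketo acid comes from γ‑acylation of the dianion of O‑benzyl feruloylacetone by the ester arm of a chiral 3‑arylglutaric hemiester.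
- The stereocentre comes from organocatalytic desymmetrisation of the prochiral 3‑arylglutaric anhydride. Both guaiacyl rings are bought as O‑benzylvanillin.

Assumption: the target stereocentre is (4R) as read from the SMILES, and the pseudo‑enantiomer of the cinchona catalyst in step 3 (both are available) is chosen so that the (S)‑hemiester is obtained; the sense must be confirmed on the first run.

**Step 1**
Reactants: 1 4‑(benzyloxy)‑3‑methoxybenzaldehyde (O‑benzylvanillin); 2 ethyl acetoacetate (2.1 equiv)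
Product: 4 3‑[4‑(benzyloxy)‑3‑methoxyphenyl]pentanedioic acid, via diethyl 2,4‑diacetyl‑3‑arylpentanedioate 3 (not isolated)
Conditions: piperidine (10 mol%), EtOH, rt, 48 h; then 50% aq NaOH, reflux, 3 h; conc. HCl to pH 1
Reagents that add atoms: sodium hydroxide (aqueous; its oxygen ends in the two CO2H groups), [Na+].[OH-]
Why: Knoevenagel condensation followed by Michael addition of a second acetoacetate gives the bis‑adduct, and hot hydroxide then effects double retro‑Claisen deacetylation and saponification (the classical 3‑arylglutaric acid synthesis); the product is achiral (C3 is prochiral).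

**Step 2**
Reactants: 4 3‑[4‑(benzyloxy)‑3‑methoxyphenyl]pentanedioic acid
Product: 5 4‑[4‑(benzyloxy)‑3‑methoxyphenyl]oxane‑2,6‑dione (the 3‑arylglutaric anhydride)
Conditions: Ac2O, reflux, 2 h; evaporate; crystallise (toluene/heptane)
Reagents that add atoms: none
Why: Cyclodehydration of a 1,5‑diacid through the mixed anhydride gives the six‑membered cyclic anhydride, which is prochiral and carries no stereocentre yet.

**Step 3**
Reactants: 5 4‑[4‑(benzyloxy)‑3‑methoxyphenyl]oxane‑2,6‑dione
Product: 6 (3S)‑3‑[4‑(benzyloxy)‑3‑methoxyphenyl]‑5‑methoxy‑5‑oxopentanoic acid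
Conditions: MeOH (10 equiv), cinchona‑derived bifunctional sulfonamide organocatalyst (5–10 mol%, pseudo‑enantiomer selected for the (S) product), MTBE, rt, 24 h; acid wash; recrystallise to ≥98% ee
Reagents that add atoms: methanol, CO
Why: Catalytic enantioselective alcoholysis (desymmetrisation) of a prochiral cyclic anhydride, in which the quinuclidine acts as general base for MeOH while the sulfonamide N–H activates one enantiotopic carbonyl, sets the only stereocentre as (S); it becomes (R)‑C4 of the target because the CIP priorities of the two arms change later.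

**Step 4**
Reactants: 1 4‑(benzyloxy)‑3‑methoxybenzaldehyde; 7 pentane‑2,4‑dione (acetylacetone, 3 equiv)
Product: 8 (5E)‑6‑[4‑(benzyloxy)‑3‑methoxyphenyl]hex‑5‑ene‑2,4‑dione
Conditions: B2O3 (1.5 equiv), B(OnBu)3 (1.0 equiv), n‑BuNH2 (0.2 equiv, added slowly), EtOAc, 70 °C, 4 h; then 1 M HCl, 50 °C, 1 h
Reagents that add atoms: none
Why: Pabon‑type boron‑templated aldol condensation, in which the boron chelate masks the central CH2 and directs the amine‑catalysed condensation to a terminal methyl; excess acetylacetone suppresses the bis‑adduct and dehydration gives the conjugated (E)‑alkene.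

**Step 5**
Reactants: 6 (3S)‑3‑[4‑(benzyloxy)‑3‑methoxyphenyl]‑5‑methoxy‑5‑oxopentanoic acid; 8 (5E)‑6‑[4‑(benzyloxy)‑3‑methoxyphenyl]hex‑5‑ene‑2,4‑dione (3.2 equiv)
Product: 11 (4R)‑4‑[4‑(benzyloxy)‑3‑methoxyphenyl]‑5‑{(E)‑2‑[4‑(benzyloxy)‑3‑methoxyphenyl]ethenyl}‑7‑hydroxy‑3,4‑dihydro‑2H‑chromen‑2‑one, via triketo acid 9 (not isolated), via resorcinol acid 10 (not isolated)
Conditions: 8, LDA (6.3 equiv), THF, −78→0 °C, 1 h; add 6 in THF, 0 °C→rt, 4 h; then degassed 1 M aq KOH, rt, 16 h; then 3 M HCl to pH 1, 40 °C, 1 h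
Reagents that add atoms: none
Why: Harris‑type γ‑acylation (Claisen condensation) of the terminal carbanion of dilithio‑8, its only γ‑site, on the methyl ester of 6 (whose carboxylate is inert) gives the 5,7,9‑trioxo acid 9; in aqueous base the C4 methylene enolate adds to the C9 cinnamoyl carbonyl, the only six‑membered aldol mode because C9 has no enolisable flank and the carboxylate cannot engage in Dieckmann closure, and dehydration/enolisation gives the resorcinol irreversibly (Collie–Harris polyketide‑type aldol aromatisation, the laboratory counterpart of the stilbene‑synthase cyclisation), after which acid closes the lactone onto the single ortho phenol; no stereocentre is formed, and C3 of 6, which is not α to any carbonyl, is carried through unchanged.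

**Step 6**
Reactants: 11 (4R)‑4‑[4‑(benzyloxy)‑3‑methoxyphenyl]‑5‑{(E)‑2‑[4‑(benzyloxy)‑3‑methoxyphenyl]ethenyl}‑7‑hydroxy‑3,4‑dihydro‑2H‑chromen‑2‑one
Product: 12 (4R)‑7‑hydroxy‑4‑(4‑hydroxy‑3‑methoxyphenyl)‑5‑[(E)‑2‑(4‑hydroxy‑3‑methoxyphenyl)ethenyl]‑3,4‑dihydro‑2H‑chromen‑2‑one (CNP0277187.1)
Conditions: BCl3 (6 equiv), pentamethylbenzene (8 equiv), CH2Cl2, −78 °C, 1–2 h; then pH 7 aqueous buffer
Reagents that add atoms: none
Why: Lewis‑acid O‑debenzylation with a cation scavenger, in which BCl3 ionises the benzylic C–O bonds at −78 °C and pentamethylbenzene traps the benzyl cation by Friedel–Crafts alkylation, so the stilbene (hydrogenolysis is excluded), the lactone, the aryl methyl ethers and the stereocentre are left untouched.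

**Compound list**
1 | 4‑(benzyloxy)‑3‑methoxybenzaldehyde | COc1cc(C=O)ccc1OCc1ccccc1 | starting material
2 | ethyl acetoacetate | CCOC(=O)CC(C)=O | starting material
3 | diethyl 2,4‑diacetyl‑3‑[4‑(benzyloxy)‑3‑methoxyphenyl]pentanedioate (diastereomer mixture) | CCOC(=O)C(C(C)=O)C(c1ccc(OCc2ccccc2)c(OC)c1)C(C(C)=O)C(=O)OCC | intermediate
4 | 3‑[4‑(benzyloxy)‑3‑methoxyphenyl]pentanedioic acid | OC(=O)CC(c1ccc(OCc2ccccc2)c(OC)c1)CC(=O)O | intermediate
5 | 4‑[4‑(benzyloxy)‑3‑methoxyphenyl]oxane‑2,6‑dione | O=C1CC(c2ccc(OCc3ccccc3)c(OC)c2)CC(=O)O1 | intermediate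
6 | (3S)‑3‑[4‑(benzyloxy)‑3‑methoxyphenyl]‑5‑methoxy‑5‑oxopentanoic acid | COC(=O)C[C@@H](c1ccc(OCc2ccccc2)c(OC)c1)CC(=O)O | intermediate
7 | pentane‑2,4‑dione | CC(=O)CC(C)=O | starting material
8 | (5E)‑6‑[4‑(benzyloxy)‑3‑methoxyphenyl]hex‑5‑ene‑2,4‑dione | CC(=O)CC(=O)/C=C/c1ccc(OCc2ccccc2)c(OC)c1 | intermediate
9 | (3R,10E)‑3,11‑bis[4‑(benzyloxy)‑3‑methoxyphenyl]‑5,7,9‑trioxoundec‑10‑enoic acid | OC(=O)C[C@H](c1ccc(OCc2ccccc2)c(OC)c1)CC(=O)CC(=O)CC(=O)/C=C/c1ccc(OCc2ccccc2)c(OC)c1 | intermediate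
10 | (3R)‑3‑[4‑(benzyloxy)‑3‑methoxyphenyl]‑3‑{2‑[(E)‑2‑(4‑(benzyloxy)‑3‑methoxyphenyl)ethenyl]‑4,6‑dihydroxyphenyl}propanoic acid | OC(=O)C[C@H](c1ccc(OCc2ccccc2)c(OC)c1)c1c(O)cc(O)cc1/C=C/c1ccc(OCc2ccccc2)c(OC)c1 | intermediate
11 | (4R)‑4‑[4‑(benzyloxy)‑3‑methoxyphenyl]‑5‑{(E)‑2‑[4‑(benzyloxy)‑3‑methoxyphenyl]ethenyl}‑7‑hydroxy‑3,4‑dihydro‑2H‑chromen‑2‑one | COc1cc(/C=C/c2cc(O)cc3c2[C@@H](c2ccc(OCc4ccccc4)c(OC)c2)CC(=O)O3)ccc1OCc1ccccc1 | intermediate
12 | (4R)‑7‑hydroxy‑4‑(4‑hydroxy‑3‑methoxyphenyl)‑5‑[(E)‑2‑(4‑hydroxy‑3‑methoxyphenyl)ethenyl]‑3,4‑dihydro‑2H‑chromen‑2‑one | COc1cc(/C=C/c2cc(O)cc3c2[C@@H](c2ccc(O)c(OC)c2)CC(=O)O3)ccc1O | target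

**Total step count:** 6
**Longest linear sequence:** 5 steps (1 → 4 → 5 → 6 → 11 → 12)

**Three steps most likely to fail**

1. Step 5 (acylation/aromatisation/lactonisation cascade). The risks are enolisation of the methyl ester of 6 by the dianion instead of acylation, and retro‑Claisen cleavage or reversible 6‑endo conjugate addition onto the cinnamoyl unit competing with the aldol closure. The fallback sets out from 5 and returns at 11. Methanolysis of 5 with the pseudo‑enantiomeric catalyst gives (3R)‑3‑[4‑(benzyloxy)‑3‑methoxyphenyl]‑5‑methoxy‑5‑oxopentanoic acid F1. Its free acid arm, which now becomes the C4a–C8a arm, is activated with carbonyldiimidazole to methyl (3R)‑3‑[4‑(benzyloxy)‑3‑methoxyphenyl]‑5‑(1H‑imidazol‑1‑yl)‑5‑oxopentanoate F2. F2 acylates dilithio‑8 at −78 °C, where N‑acylimidazoles add much faster than they enolise, to give the isolated methyl (3R,10E)‑3,11‑bis[4‑(benzyloxy)‑3‑methoxyphenyl]‑5,7,9‑trioxoundec‑10‑enoate F3. Aqueous KOH (saponification plus aldol aromatisation) followed by HCl then gives 11. Isolating F3 also allows the cyclisation to be optimised separately, for example under pH 9–10 buffer.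

2. Step 3 (desymmetrisation). The risks are insufficient ee with this electron‑rich aryl group or the wrong sense of induction. The fallback sets out from 4 and returns at 6. Fischer esterification (MeOH, H2SO4) gives dimethyl 3‑[4‑(benzyloxy)‑3‑methoxyphenyl]pentanedioate F4. Hydrolase‑catalysed enantiotopos‑selective mono‑hydrolysis in pH 7–8 buffer then gives 6; pig liver esterase, α‑chymotrypsin and immobilised Candida antarctica lipase B would be screened for the (S) sense.

3. Step 4 (mono‑condensation). The risk is over‑condensation to the curcumin‑type bis‑adduct and a low yield of 8. The fallback sets out from 1 and returns at 8. Claisen–Schmidt condensation of 1 with excess acetone (aq NaOH) gives (3E)‑4‑[4‑(benzyloxy)‑3‑methoxyphenyl]but‑3‑en‑2‑one F5. Crossed Claisen C‑acetylation of its methyl ketone with ethyl acetate (NaH, THF) then gives 8.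

**Further compounds**
F1 | step 5 | (3R)‑3‑[4‑(benzyloxy)‑3‑methoxyphenyl]‑5‑methoxy‑5‑oxopentanoic acid | COC(=O)C[C@H](c1ccc(OCc2ccccc2)c(OC)c1)CC(=O)O
F2 | step 5 | methyl (3R)‑3‑[4‑(benzyloxy)‑3‑methoxyphenyl]‑5‑(1H‑imidazol‑1‑yl)‑5‑oxopentanoate | COC(=O)C[C@H](c1ccc(OCc2ccccc2)c(OC)c1)CC(=O)n1ccnc1
F3 | step 5 | methyl (3R,10E)‑3,11‑bis[4‑(benzyloxy)‑3‑methoxyphenyl]‑5,7,9‑trioxoundec‑10‑enoate | COC(=O)C[C@H](c1ccc(OCc2ccccc2)c(OC)c1)CC(=O)CC(=O)CC(=O)/C=C/c1ccc(OCc2ccccc2)c(OC)c1
F4 | step 3 | dimethyl 3‑[4‑(benzyloxy)‑3‑methoxyphenyl]pentanedioate | COC(=O)CC(c1ccc(OCc2ccccc2)c(OC)c1)CC(=O)OC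
F5 | step 4 | (3E)‑4‑[4‑(benzyloxy)‑3‑methoxyphenyl]but‑3‑en‑2‑one | CC(=O)/C=C/c1ccc(OCc2ccccc2)c(OC)c1
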